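The dihydrofuran ring (O1, C2, C3, C3a, C7a) plus its CMe2 side chain hides an isoprene unit fused to an o-oxygenated aryl edge. It is therefore made in one catalytic operation, an enantioselective Heck/Tsuji–Trost heteroannulation of an o-iodophenol with isoprene. This forges C3–C3a and C2–O1 and sets C2 under ligand control. The iodophenol is 6-iodonaringenin. The cheap flavanone already holds every other carbon of the target, and its temporary pyranone ring masks the enone and one ortho-hydroxyl. Markovnikov hydration of the isopropenyl group and a final retro-oxa-Michael opening, which erases the racemic flavanone centre, complete a four-step, protecting-group-free route.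

Key step: step 2

Remark: commercial naringenin is taken as the racemate and its flavanone centre is drawn without configuration, because step 4 destroys it, so 4–6 are epimer pairs carried on together. Any 8-iodo isomer from step 1 would lead through the same steps to the same chalcone 8.

Step 1
Reactants: 1 (±)-naringenin
Product: 2 (±)-6-iodonaringenin
Conditions: NIS (1.0 equiv), DMF, 0 °C to rt, dark
Reagents that add atoms: N-iodosuccinimide, O=C1CCC(=O)N1I
Why: Electrophilic aromatic iodination (SEAr): the phloroglucinol-type A ring is far more nucleophilic than the B-ring phenol, neutral NIS attacks 5-hydroxyflavonoids at C6 between the two free hydroxyls, one equivalent of reagent should hold the reaction at the mono-iodide, and no stereocentre is formed.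

Step 2
Reactants: 2 (±)-6-iodonaringenin; 3 isoprene
Product: 4 (2S,7RS)-4-hydroxy-7-(4-hydroxyphenyl)-2-(prop-1-en-2-yl)-2,3,6,7-tetrahydro-5H-furo[3,2-g]chromen-5-one
Conditions: Pd2(dba)3·CHCl3 (cat.), chiral sulfinamide monophosphine L* (TY-Phos type, enantiomer that delivers 2S, cat.), PhONa (2.2 equiv), 3 (5 equiv), 1,4-dioxane, 70 °C, sealed tube, Ar
Reagents that add atoms: none
Why: Pd(0)L* inserts into the C6–I bond of 2, the aryl group migrates to the terminal CH2 of the less substituted vinyl end of isoprene (this carbon becomes C3), and the catalyst-bound η3-allyl unit is captured at its internal terminus by the neighbouring 7-phenoxide, so C3–C3a and C2–O1 are made in one catalytic cycle. The reaction type is the enantioselective Heck/Tsuji–Trost (Larock-type) heteroannulation of o-halophenols with 1,3-dienes, which is established for isoprene and tolerates aryl ketones. The dihydrofuran closes in a 5-exo mode by anti attack of oxygen on the allyl terminus, whereas attack at the CH2 terminus would need a seven-membered ring. C2 is controlled by the chiral ligand alone: the two faces of the allyl unit can exchange by η3–η1–η3 slippage through its unsubstituted CH2 terminus and the ligand pocket selects the one that leads to 2S, while the remote racemic flavanone centre has no influence, so both epimers of 2 should give 2S. The step needs O-regioselectivity between the two hydroxyls that flank C6: O7, para to the carbonyl, is the acidic one and is ionised by PhONa, whereas O5 is locked in the hydrogen bond to C4=O and closure through it would sacrifice that chelate. It also needs insertion at the monosubstituted rather than the 1,1-disubstituted alkene of isoprene, which the steric demand of the doubly ortho-substituted arylpalladium reinforces.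

Step 3
Reactants: 4 (2S,7RS)-isopropenyl furoflavanone
Product: 6 (2S,7RS)-4-hydroxy-7-(4-hydroxyphenyl)-2-(2-hydroxypropan-2-yl)-2,3,6,7-tetrahydro-5H-furo[3,2-g]chromen-5-one, via tertiary hydroperoxide 5 (not isolated)
Conditions: Co(acac)2 (cat.), PhSiH3, O2 (1 atm), THF, rt; then PPh3, rt
Reagents that add atoms: dioxygen, O=O
Why: Mukaiyama hydration: cobalt hydride transfers H• to the terminal CH2 of the 1,1-disubstituted alkene (Markovnikov), the tertiary radical is trapped by O2 faster than it can fragment and PPh3 reduces hydroperoxide 5, while the new carbinol carbon is not stereogenic, C2 is untouched and the enone, masked as the saturated pyranone, offers no competing acceptor.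

Step 4
Reactants: 6 (2S,7RS)-hydroxyisopropyl furoflavanone
Product: 8 (S,E)-1-[4,6-dihydroxy-2-(2-hydroxypropan-2-yl)-2,3-dihydrobenzofuran-5-yl]-3-(4-hydroxyphenyl)prop-2-en-1-one, via tripotassium chalconate 7 (not isolated)
Conditions: KOH (aq, excess), EtOH, N2, rt; then poured into ice-cold 2 M HCl (pH 2), rapid extraction with EtOAc
Reagents that add atoms: none
Why: Retro-oxa-Michael (E1cB) opening, well established for simple 5,7-dihydroxyflavanones: strong base drives the flavanone–chalcone equilibrium to the delocalised (E)-chalcone phenolate 7 and a fast quench into cold acid protonates it at a pH where re-closure is slow, the racemic flavanone centre becomes sp2 so both epimers give one product, and C2 of the dihydrofuran carries no acidic hydrogen and is retained.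

Compound list
1 | (±)-naringenin (5,7,4'-trihydroxyflavanone) | O=C1CC(c2ccc(O)cc2)Oc2cc(O)cc(O)c12 | starting material
2 | (±)-6-iodonaringenin | O=C1CC(c2ccc(O)cc2)Oc2cc(O)c(I)c(O)c12 | intermediate
3 | isoprene (2-methylbuta-1,3-diene) | C=CC(C)=C | starting material
4 | (2S,7RS)-4-hydroxy-7-(4-hydroxyphenyl)-2-(prop-1-en-2-yl)-2,3,6,7-tetrahydro-5H-furo[3,2-g]chromen-5-one | CC(=C)[C@@H]1Cc2c(O1)cc1OC(c3ccc(O)cc3)CC(=O)c1c2O | intermediate
5 | (2S,7RS)-2-(2-hydroperoxypropan-2-yl) analogue of 6 (not isolated) | CC(C)(OO)[C@@H]1Cc2c(O1)cc1OC(c3ccc(O)cc3)CC(=O)c1c2O | intermediate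
6 | (2S,7RS)-4-hydroxy-7-(4-hydroxyphenyl)-2-(2-hydroxypropan-2-yl)-2,3,6,7-tetrahydro-5H-furo[3,2-g]chromen-5-one | CC(C)(O)[C@@H]1Cc2c(O1)cc1OC(c3ccc(O)cc3)CC(=O)c1c2O | intermediate
7 | tripotassium salt of chalcone 8 (not isolated) | CC(C)(O)[C@@H]1Cc2c(cc([O-])c(C(=O)/C=C/c3ccc([O-])cc3)c2[O-])O1.[K+].[K+].[K+] | intermediate
8 | (S,E)-1-[4,6-dihydroxy-2-(2-hydroxypropan-2-yl)-2,3-dihydrobenzofuran-5-yl]-3-(4-hydroxyphenyl)prop-2-en-1-one | CC(C)(O)[C@@H]1Cc2c(cc(O)c(C(=O)/C=C/c3ccc(O)cc3)c2O)O1 | target

Total step count: 4. Longest linear sequence: 4.

Steps most likely to fail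

Step 2. Oxidative addition at the electron-rich, doubly ortho-oxygenated C–I bond may be slow, so hydrodeiodination could compete. Base-induced opening of the pyranone may blur the choice between the flanking oxygens. Re-ionisation of the allylic aryl ether by Pd(0) may erode the enantiomeric purity. The fallback sets out from 2 and returns at 6, bypassing steps 2 and 3.
- Peracetylation (Ac2O, pyridine, DMAP) would give 6-iodonaringenin triacetate F1.
- Stille coupling with tributyl(3-methylbut-2-enyl)stannane (Pd(PPh3)4, DMF, 80 °C) would give 6-prenylnaringenin triacetate F2.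
- Shi epoxidation with the D-fructose-derived ketone (Oxone, K2CO3 buffer, MeCN/DMM, 0 °C) should give, by the spiro transition-state model, the (R)-epoxide triacetate F3.
- K2CO3 in MeOH would remove the acetates, and the freed 7-phenoxide should open the epoxide 5-exo-tet at its secondary carbon with inversion, giving (2S)-6.

Step 4. The chalcone may re-close to the flavanone while the pH passes through neutrality on quenching or during purification, and prolonged exposure to strong base may cause retro-aldol cleavage. The fallback sets out from 6 and returns at 8.
- The flavanone would be opened under aprotic conditions and the phenolates trapped as they form (KHMDS, then TBSCl, THF/DMF, −20 °C to rt). This should give the tris-TBS chalcone F4, which cannot re-close and can be purified without haste.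
- Et3N·3HF in THF at 0 °C, a mildly acidic fluoride source that never generates a free phenolate, would then release 8.

Step 3. The free phenols may interfere with the cobalt/O2 radical process through phenol oxidation or chain inhibition, and the tertiary radical may fragment with loss of the aryloxy group. The fallback sets out from 4 and returns at 7.
- Acetylation (Ac2O, pyridine, DMAP) would give the isopropenyl flavanone diacetate F5.
- The same hydration on this phenol-free, less electron-rich substrate would pass through the hydroperoxide diacetate F6 to the hydroxyisopropyl flavanone diacetate F7.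
- The KOH treatment of step 4 would saponify both acetates and open the pyranone in the same operation, so only one step is added.

Further compounds
F1 | step 2 | (±)-6-iodonaringenin triacetate | CC(=O)Oc1ccc(cc1)C1CC(=O)c2c(O1)cc(OC(C)=O)c(I)c2OC(C)=O
F2 | step 2 | (±)-6-prenylnaringenin triacetate | CC(=O)Oc1ccc(cc1)C1CC(=O)c2c(O1)cc(OC(C)=O)c(CC=C(C)C)c2OC(C)=O
F3 | step 2 | 6-{[(2R)-3,3-dimethyloxiran-2-yl]methyl}naringenin triacetate (flavanone epimers) | CC(=O)Oc1ccc(cc1)C1CC(=O)c2c(O1)cc(OC(C)=O)c(C[C@H]1OC1(C)C)c2OC(C)=O
F4 | step 4 | tris-O-TBS ether of chalcone 8 | CC(C)(O)[C@@H]1Cc2c(cc(O[Si](C)(C)C(C)(C)C)c(C(=O)/C=C/c3ccc(O[Si](C)(C)C(C)(C)C)cc3)c2O[Si](C)(C)C(C)(C)C)O1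
F5 | step 3 | diacetate of 4 | CC(=C)[C@@H]1Cc2c(O1)cc1OC(c3ccc(OC(C)=O)cc3)CC(=O)c1c2OC(C)=O
F6 | step 3 | diacetate of hydroperoxide 5 | CC(C)(OO)[C@@H]1Cc2c(O1)cc1OC(c3ccc(OC(C)=O)cc3)CC(=O)c1c2OC(C)=O
F7 | step 3 | diacetate of 6 | CC(C)(O)[C@@H]1Cc2c(O1)cc1OC(c3ccc(OC(C)=O)cc3)CC(=O)c1c2OC(C)=O
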